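The seven-membered ring (1-benzoxepine numbering) is cut at the bond between ring A carbon C5a and the ketone carbon C5 and at the C3–C4 bond, which removes the two-carbon keto-ester unit C4–C5. The key step exploits the 1,3-dicarbonyl at C4/C5 and the phloroglucinol-type ring A: an acyclic α-diazo-β-keto ester, in which benzylic C3 is still bonded to C5 and ring A hangs on O1, is heated. Wolff rearrangement shifts C3 from C5 to C4 with retention, and the α-oxo ketene so formed acylates ring A ortho to O1, closing the benzoxepinone. C2 and C3 are set earlier by an Ireland–Claisen rearrangement with chirality transfer; the diamide side chain enters last by β-keto ester aminolysis.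

Key step: step 11

Remark: atom labels O1, C2, C3, C4, C5 and C5a follow the 1-benzoxepine numbering of the target and are used for the same atoms in the open-chain precursors; ring A is the dimethoxy-substituted benzo ring; PMB = 4-methoxybenzyl.
Remark: C4 lies between two carbonyl groups and is assumed to equilibrate to the configuration trans to the C3 phenyl group, which is the one in the target.

Step 1
Reactants: 1 (R)-but-3-yn-2-ol; 2 iodobenzene
Product: 3 (R)-4-phenylbut-3-yn-2-ol
Conditions: PdCl2(PPh3)2 (cat.), CuI (cat.), Et3N, THF, rt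
Reagents that add atoms: none
Why: Sonogashira coupling of a terminal alkyne with an aryl iodide tolerates the free alcohol and leaves the purchased carbinol stereocentre untouched.

Step 2
Reactants: 3 (R)-4-phenylbut-3-yn-2-ol
Product: 4 (2R,3Z)-4-phenylbut-3-en-2-ol
Conditions: H2 (1 atm), Pd/CaCO3 poisoned with Pb(OAc)2, quinoline, EtOAc, rt
Reagents that add atoms: none
Why: Lindlar semihydrogenation should add hydrogen syn to the alkyne and stop at the cis-alkene.

Step 3
Reactants: 5 4-hydroxymandelic acid (racemic)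
Product: 6 PMB 2-hydroxy-2-[4-(PMB-oxy)phenyl]acetate (racemic)
Conditions: 4-methoxybenzyl chloride (2.2 equiv), K2CO3, NaI (cat.), DMF, 40 °C
Reagents that add atoms: 4-methoxybenzyl chloride, COc1ccc(CCl)cc1
Why: Williamson-type O-alkylation of phenoxide and carboxylate under carbonate conditions should leave the far less acidic secondary alcohol free.

Step 4
Reactants: 6 PMB 2-hydroxy-2-[4-(PMB-oxy)phenyl]acetate; 7 3,5-dimethoxyphenol
Product: 8 PMB 2-(3,5-dimethoxyphenoxy)-2-[4-(PMB-oxy)phenyl]acetate (racemic)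
Conditions: PPh3, DIAD, toluene, 0 °C to rt
Reagents that add atoms: none
Why: Mitsunobu etherification of an α-hydroxy ester with an acidic phenol forms the O1–C2 aryl ether at the activated benzylic carbon; the centre is racemic here and is erased later by enolisation.

Step 5
Reactants: 8 PMB 2-(3,5-dimethoxyphenoxy)-2-[4-(PMB-oxy)phenyl]acetate
Product: 9 2-(3,5-dimethoxyphenoxy)-2-[4-(PMB-oxy)phenyl]acetic acid (racemic)
Conditions: LiOH·H2O, THF/MeOH/H2O, rt; then 10% citric acid
Reagents that add atoms: lithium hydroxide, [Li+].[OH-]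
Why: saponification of the unhindered ester by acyl–oxygen cleavage should spare both aryl ethers.

Step 6
Reactants: 9 2-(3,5-dimethoxyphenoxy)-2-[4-(PMB-oxy)phenyl]acetic acid; 4 (2R,3Z)-4-phenylbut-3-en-2-ol
Product: 10 (2R,3Z)-4-phenylbut-3-en-2-yl 2-(3,5-dimethoxyphenoxy)-2-[4-(PMB-oxy)phenyl]acetate (both epimers at the acetate carbon)
Conditions: EDC·HCl, DMAP (cat.), CH2Cl2, 0 °C to rt
Reagents that add atoms: none
Why: carbodiimide (Steglich-type) esterification acylates the alcohol oxygen without touching the carbinol centre or the cis-alkene, and both epimers converge in the next step.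

Step 7
Reactants: 10 (2R,3Z)-4-phenylbut-3-en-2-yl 2-(3,5-dimethoxyphenoxy)-2-[4-(PMB-oxy)phenyl]acetate
Product: 13 PMB (2S,3S,4E)-2-(3,5-dimethoxyphenoxy)-2-[4-(PMB-oxy)phenyl]-3-phenylhex-4-enoate, via silyl ketene acetal 11 (not isolated), via trimethylsilyl ester 12 (not isolated)
Conditions: LiN(SiMe3)2, THF, −78 °C; Me3SiCl, −78 to 50 °C; then CsF, 4-methoxybenzyl chloride, DMF, rt
Reagents that add atoms: 4-methoxybenzyl chloride, COc1ccc(CCl)cc1
Why: Ireland–Claisen rearrangement, in which the lithium enolate chelated through the aryloxy oxygen is silylated with OAr cis to OSiMe3 and a chair transition state (carbinol methyl equatorial, cis-phenyl axial) forms C2–C3 and should set 2S and 3S by chirality transfer from the (R)-carbinol, after which fluoride-mediated alkylation of the silyl ester protects the new acid.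

Step 8
Reactants: 13 PMB (2S,3S,4E)-2-(3,5-dimethoxyphenoxy)-2-[4-(PMB-oxy)phenyl]-3-phenylhex-4-enoate
Product: 15 PMB (2S,3S)-2-(3,5-dimethoxyphenoxy)-2-[4-(PMB-oxy)phenyl]-4-oxo-3-phenylbutanoate, via 4,5-diol 14 (not isolated)
Conditions: OsO4 (cat.), NaIO4, 2,6-lutidine, 1,4-dioxane/H2O, rt; crude aldehyde used at once
Reagents that add atoms: osmium tetroxide (catalytic oxygen carrier), O=[Os](=O)(=O)=O; sodium periodate (terminal oxidant), [Na+].[O-]I(=O)(=O)=O
Why: Lemieux–Johnson cleavage (dihydroxylation, then periodate glycol cleavage) of the only alkene should give the aldehyde that carries the future C5 without oxidising the electron-rich arenes, the buffered medium protecting the α-phenyl centre.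

Step 9
Reactants: 15 PMB (2S,3S)-2-(3,5-dimethoxyphenoxy)-2-[4-(PMB-oxy)phenyl]-4-oxo-3-phenylbutanoate
Product: 16 1-ethyl 6-PMB (4S,5S)-5-(3,5-dimethoxyphenoxy)-5-[4-(PMB-oxy)phenyl]-3-oxo-4-phenylhexanedioate
Conditions: ethyl diazoacetate, SnCl2 (20 mol %), CH2Cl2, rt
Reagents that add atoms: ethyl diazoacetate, CCOC(=O)C=[N+]=[N-]
Why: Roskamp homologation, in which the diazo carbon adds to the Lewis-acid-activated aldehyde and a 1,2-hydride shift with loss of N2 gives the β-keto ester under non-basic conditions that should spare the α-phenyl centre and the β-aryloxy group.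

Step 10
Reactants: 16 1-ethyl 6-PMB (4S,5S)-5-(3,5-dimethoxyphenoxy)-5-[4-(PMB-oxy)phenyl]-3-oxo-4-phenylhexanedioate
Product: 17 1-ethyl 6-PMB (4S,5S)-2-diazo-5-(3,5-dimethoxyphenoxy)-5-[4-(PMB-oxy)phenyl]-3-oxo-4-phenylhexanedioate
Conditions: 4-acetamidobenzenesulfonyl azide, Et3N, MeCN, 0 °C to rt
Reagents that add atoms: 4-acetamidobenzenesulfonyl azide, CC(=O)Nc1ccc(cc1)S(=O)(=O)N=[N+]=[N-]
Why: Regitz diazo transfer to the doubly activated methylene, the only position triethylamine deprotonates, so C3 should keep its configuration.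

Step 11
Reactants: 17 1-ethyl 6-PMB (4S,5S)-2-diazo-5-(3,5-dimethoxyphenoxy)-5-[4-(PMB-oxy)phenyl]-3-oxo-4-phenylhexanedioate
Product: 19 4-ethyl 2-PMB (2S,3S,4R)-6,8-dimethoxy-2-[4-(PMB-oxy)phenyl]-5-oxo-3-phenyl-2,3,4,5-tetrahydro-1-benzoxepine-2,4-dicarboxylate, via ethoxycarbonyl ketene 18 (not isolated)
Conditions: 1,2-dichlorobenzene (0.005 M), 160 °C, 1 h, argon
Reagents that add atoms: none
Why: Proposed new method: loss of N2 from the 2-diazo-1,3-dicarbonyl unit is coupled to a 1,2-shift of benzylic C3 from the ketone carbon (the future C5) to the diazo carbon (the future C4), a Wolff rearrangement that forms C3–C4 and leaves C5 as the sp carbon of (ethoxycarbonyl)ketene 18; this carbon is then attacked by ring A carbon C5a, forming C5–C5a, and the enol tautomerises to the β-keto ester. The closest known reaction types are the thermal Wolff rearrangement of α-diazo-β-keto esters to alkoxycarbonylketenes and the intramolecular Friedel–Crafts acylation of electron-rich arenes by acylketenes released from Meldrum's acid derivatives, which also gives seven-membered aryl ketones; their union in one flask with an uncatalysed arene capture is the untested part. The oxepinone ring closes by intramolecular electrophilic aromatic substitution, a 7-exo-dig attack of C5a on the ketene carbon. C3 migrates with retention, as the migrating carbon does in every Wolff shift, C2 is not touched, and C4 is set on tautomerisation under thermodynamic control, trans to the C3 phenyl group. The step needs the ketene to be taken by ring A and not by a second ketene or by the other arenes: high dilution, the gem-disubstituted C2 in the tether and the phloroglucinol-type activation of C5a (ortho to O1 and to OMe, para to OMe; the two positions ortho to O1 are equivalent) should secure this, while the phenyl ring and the reachable carbons of the alkoxyphenyl ring are not activated.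

Step 12
Reactants: 20 glycolaldehyde dimer (1,4-dioxane-2,5-diol); 21 ethyl 2-(triphenylphosphoranylidene)propanoate
Product: 22 ethyl (2E)-4-hydroxy-2-methylbut-2-enoate
Conditions: CH2Cl2, 40 °C
Reagents that add atoms: none
Why: Wittig olefination of the aldehyde released from the dimer with a stabilised α-branched ylide should give the E-trisubstituted enoate.

Step 13
Reactants: 22 ethyl (2E)-4-hydroxy-2-methylbut-2-enoate
Product: 23 (2E)-4-hydroxy-2-methylbut-2-enoic acid
Conditions: LiOH, THF/H2O, 0 °C to rt; then HCl to pH 3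
Reagents that add atoms: lithium hydroxide, [Li+].[OH-]
Why: ester saponification should leave the alkene geometry and the allylic alcohol unchanged.

Step 14
Reactants: 23 (2E)-4-hydroxy-2-methylbut-2-enoic acid; 24 tert-butyl (4-aminobutyl)carbamate
Product: 25 tert-butyl {4-[(2E)-4-hydroxy-2-methylbut-2-enamido]butyl}carbamate
Conditions: EDC·HCl, HOBt, iPr2NEt, CH2Cl2/DMF, 0 °C to rt
Reagents that add atoms: none
Why: carbodiimide/HOBt amide coupling should acylate the primary amine in preference to the primary alcohol.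

Step 15
Reactants: 25 tert-butyl {4-[(2E)-4-hydroxy-2-methylbut-2-enamido]butyl}carbamate
Product: 26 (2E)-N-(4-aminobutyl)-4-hydroxy-2-methylbut-2-enamide hydrochloride
Conditions: HCl (4 M in 1,4-dioxane), 0 °C to rt
Reagents that add atoms: hydrogen chloride, Cl
Why: acidolytic removal of the Boc group should give the amine salt while the electron-poor allylic alcohol resists ionisation.

Step 16
Reactants: 19 4-ethyl 2-PMB (2S,3S,4R)-6,8-dimethoxy-2-[4-(PMB-oxy)phenyl]-5-oxo-3-phenyl-2,3,4,5-tetrahydro-1-benzoxepine-2,4-dicarboxylate; 26 (2E)-N-(4-aminobutyl)-4-hydroxy-2-methylbut-2-enamide hydrochloride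
Product: 28 PMB (2S,3S,4R)-4-({4-[(2E)-4-hydroxy-2-methylbut-2-enamido]butyl}carbamoyl)-6,8-dimethoxy-2-[4-(PMB-oxy)phenyl]-5-oxo-3-phenyl-2,3,4,5-tetrahydro-1-benzoxepine-2-carboxylate, via aroyl ketene 27 (not isolated)
Conditions: iPr2NEt, DMAP (cat.), toluene/1,4-dioxane, 120 °C, sealed tube
Reagents that add atoms: none
Why: thermal aminolysis of a β-keto ester through its α-oxo ketene, which the primary amine should capture faster than the alcohol, while the hindered C2 ester is inert and C4 is re-set trans to the C3 phenyl group on tautomerisation.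

Step 17
Reactants: 28 PMB (2S,3S,4R)-4-({4-[(2E)-4-hydroxy-2-methylbut-2-enamido]butyl}carbamoyl)-6,8-dimethoxy-2-[4-(PMB-oxy)phenyl]-5-oxo-3-phenyl-2,3,4,5-tetrahydro-1-benzoxepine-2-carboxylate
Product: 29 (2S,3S,4R)-4-({4-[(2E)-4-hydroxy-2-methylbut-2-enamido]butyl}carbamoyl)-2-(4-hydroxyphenyl)-6,8-dimethoxy-5-oxo-3-phenyl-2,3,4,5-tetrahydro-1-benzoxepine-2-carboxylic acid (CNP0300324.1)
Conditions: TFA, anisole, CH2Cl2, 0 °C
Reagents that add atoms: none
Why: acidolysis of the PMB ester and the PMB aryl ether through the 4-methoxybenzyl cation, trapped by anisole, should free the acid and the phenol, while the α-carboxyl group disfavours ionisation of the C2–O1 ether and no stereocentre is involved.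

Compound list
1 | (R)-but-3-yn-2-ol | C[C@@H](O)C#C | starting material
2 | iodobenzene | Ic1ccccc1 | starting material
3 | (R)-4-phenylbut-3-yn-2-ol | C[C@@H](O)C#Cc1ccccc1 | intermediate
4 | (2R,3Z)-4-phenylbut-3-en-2-ol | C[C@@H](O)/C=C\c1ccccc1 | intermediate
5 | 4-hydroxymandelic acid (racemic) | OC(C(=O)O)c1ccc(O)cc1 | starting material
6 | 4-methoxybenzyl 2-hydroxy-2-{4-[(4-methoxybenzyl)oxy]phenyl}acetate (racemic) | COc1ccc(COC(=O)C(O)c2ccc(OCc3ccc(OC)cc3)cc2)cc1 | intermediate
7 | 3,5-dimethoxyphenol | COc1cc(O)cc(OC)c1 | starting material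
8 | 4-methoxybenzyl 2-(3,5-dimethoxyphenoxy)-2-{4-[(4-methoxybenzyl)oxy]phenyl}acetate (racemic) | COc1cc(OC)cc(OC(C(=O)OCc2ccc(OC)cc2)c2ccc(OCc3ccc(OC)cc3)cc2)c1 | intermediate
9 | 2-(3,5-dimethoxyphenoxy)-2-{4-[(4-methoxybenzyl)oxy]phenyl}acetic acid (racemic) | COc1cc(OC)cc(OC(C(=O)O)c2ccc(OCc3ccc(OC)cc3)cc2)c1 | intermediate
10 | (2R,3Z)-4-phenylbut-3-en-2-yl 2-(3,5-dimethoxyphenoxy)-2-{4-[(4-methoxybenzyl)oxy]phenyl}acetate (both epimers at the acetate carbon) | COc1cc(OC)cc(OC(C(=O)O[C@H](C)/C=C\c2ccccc2)c2ccc(OCc3ccc(OC)cc3)cc2)c1 | intermediate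
11 | trimethylsilyl ketene acetal of 10, aryloxy group cis to OSiMe3 | COc1cc(OC)cc(O/C(c2ccc(OCc3ccc(OC)cc3)cc2)=C(\O[Si](C)(C)C)O[C@H](C)/C=C\c2ccccc2)c1 | intermediate (not isolated)
12 | trimethylsilyl (2S,3S,4E)-2-(3,5-dimethoxyphenoxy)-2-{4-[(4-methoxybenzyl)oxy]phenyl}-3-phenylhex-4-enoate | COc1cc(OC)cc(O[C@](C(=O)O[Si](C)(C)C)(c2ccc(OCc3ccc(OC)cc3)cc2)[C@H](c2ccccc2)/C=C/C)c1 | intermediate (not isolated)
13 | 4-methoxybenzyl (2S,3S,4E)-2-(3,5-dimethoxyphenoxy)-2-{4-[(4-methoxybenzyl)oxy]phenyl}-3-phenylhex-4-enoate | COc1cc(OC)cc(O[C@](C(=O)OCc2ccc(OC)cc2)(c2ccc(OCc3ccc(OC)cc3)cc2)[C@H](c2ccccc2)/C=C/C)c1 | intermediate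
14 | 4-methoxybenzyl (2S,3R)-2-(3,5-dimethoxyphenoxy)-4,5-dihydroxy-2-{4-[(4-methoxybenzyl)oxy]phenyl}-3-phenylhexanoate (diol diastereomers) | COc1cc(OC)cc(O[C@](C(=O)OCc2ccc(OC)cc2)(c2ccc(OCc3ccc(OC)cc3)cc2)[C@H](c2ccccc2)C(O)C(C)O)c1 | intermediate (not isolated)
15 | 4-methoxybenzyl (2S,3S)-2-(3,5-dimethoxyphenoxy)-2-{4-[(4-methoxybenzyl)oxy]phenyl}-4-oxo-3-phenylbutanoate | COc1cc(OC)cc(O[C@](C(=O)OCc2ccc(OC)cc2)(c2ccc(OCc3ccc(OC)cc3)cc2)[C@H](c2ccccc2)C=O)c1 | intermediate
16 | 1-ethyl 6-(4-methoxybenzyl) (4S,5S)-5-(3,5-dimethoxyphenoxy)-5-{4-[(4-methoxybenzyl)oxy]phenyl}-3-oxo-4-phenylhexanedioate | COc1cc(OC)cc(O[C@](C(=O)OCc2ccc(OC)cc2)(c2ccc(OCc3ccc(OC)cc3)cc2)[C@H](c2ccccc2)C(=O)CC(=O)OCC)c1 | intermediate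
17 | 1-ethyl 6-(4-methoxybenzyl) (4S,5S)-2-diazo-5-(3,5-dimethoxyphenoxy)-5-{4-[(4-methoxybenzyl)oxy]phenyl}-3-oxo-4-phenylhexanedioate | COc1cc(OC)cc(O[C@](C(=O)OCc2ccc(OC)cc2)(c2ccc(OCc3ccc(OC)cc3)cc2)[C@H](c2ccccc2)C(=O)C(=[N+]=[N-])C(=O)OCC)c1 | intermediate
18 | (ethoxycarbonyl)ketene from 17, C3 now bonded to the ketene carbon C4 with retention | COc1cc(OC)cc(O[C@](C(=O)OCc2ccc(OC)cc2)(c2ccc(OCc3ccc(OC)cc3)cc2)[C@H](c2ccccc2)C(=C=O)C(=O)OCC)c1 | intermediate (not isolated)
19 | 4-ethyl 2-(4-methoxybenzyl) (2S,3S,4R)-6,8-dimethoxy-2-{4-[(4-methoxybenzyl)oxy]phenyl}-5-oxo-3-phenyl-2,3,4,5-tetrahydro-1-benzoxepine-2,4-dicarboxylate | COc1cc(OC)c2c(c1)O[C@](C(=O)OCc1ccc(OC)cc1)(c1ccc(OCc3ccc(OC)cc3)cc1)[C@H](c1ccccc1)[C@@H](C(=O)OCC)C2=O | intermediate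
20 | glycolaldehyde dimer (1,4-dioxane-2,5-diol) | OC1COC(O)CO1 | starting material
21 | ethyl 2-(triphenylphosphoranylidene)propanoate | CCOC(=O)C(C)=P(c1ccccc1)(c1ccccc1)c1ccccc1 | starting material
22 | ethyl (2E)-4-hydroxy-2-methylbut-2-enoate | CCOC(=O)/C(C)=C/CO | intermediate
23 | (2E)-4-hydroxy-2-methylbut-2-enoic acid | OC(=O)/C(C)=C/CO | intermediate
24 | tert-butyl (4-aminobutyl)carbamate | CC(C)(C)OC(=O)NCCCCN | starting material
25 | tert-butyl {4-[(2E)-4-hydroxy-2-methylbut-2-enamido]butyl}carbamate | CC(C)(C)OC(=O)NCCCCNC(=O)/C(C)=C/CO | intermediate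
26 | (2E)-N-(4-aminobutyl)-4-hydroxy-2-methylbut-2-enamide hydrochloride | [NH3+]CCCCNC(=O)/C(C)=C/CO.[Cl-] | intermediate
27 | α-oxo ketene from 19 (4-carbonylidene-5-oxobenzoxepine, 2S,3R) | COc1cc(OC)c2c(c1)O[C@](C(=O)OCc1ccc(OC)cc1)(c1ccc(OCc3ccc(OC)cc3)cc1)[C@H](c1ccccc1)C(=C=O)C2=O | intermediate (not isolated)
28 | 4-methoxybenzyl (2S,3S,4R)-4-({4-[(2E)-4-hydroxy-2-methylbut-2-enamido]butyl}carbamoyl)-6,8-dimethoxy-2-{4-[(4-methoxybenzyl)oxy]phenyl}-5-oxo-3-phenyl-2,3,4,5-tetrahydro-1-benzoxepine-2-carboxylate | COc1cc(OC)c2c(c1)O[C@](C(=O)OCc1ccc(OC)cc1)(c1ccc(OCc3ccc(OC)cc3)cc1)[C@H](c1ccccc1)[C@@H](C(=O)NCCCCNC(=O)/C(C)=C/CO)C2=O | intermediate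
29 | (2S,3S,4R)-4-({4-[(2E)-4-hydroxy-2-methylbut-2-enamido]butyl}carbamoyl)-2-(4-hydroxyphenyl)-6,8-dimethoxy-5-oxo-3-phenyl-2,3,4,5-tetrahydro-1-benzoxepine-2-carboxylic acid | COc1cc(OC)c2c(c1)O[C@](C(=O)O)(c1ccc(O)cc1)[C@H](c1ccccc1)[C@@H](C(=O)NCCCCNC(=O)/C(C)=C/CO)C2=O | target

Total step count: 17
Longest linear sequence: 11 steps (steps 3 to 11, then 16 and 17, from 4-hydroxymandelic acid)

Steps most likely to fail

Step 11 (proposed new method). Bimolecular ketene dimerisation, or capture of the ketene by traces of nucleophile, may outrun the seven-membered ring closure, and carbene-type decomposition of the diazo group may compete with the concerted shift. The fallback separates the two events with known chemistry. Setting out from 17, irradiation at 350 nm in THF/water at rt should trigger the same Wolff shift and let water capture the ketene as the malonic acid half-ester F1. Trifluoroacetic anhydride with 2,6-di-tert-butylpyridine in CH2Cl2 at 0 °C should convert F1 into the mixed trifluoroacetic anhydride F2, which acylates ring A at C5a in a classical intramolecular Friedel–Crafts acylation of a phloroglucinol-type ether and comes back to the route at 19.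

Step 7. The enolate may silylate with the opposite geometry if the aryloxy oxygen does not chelate lithium, or the rearrangement may pass through a boat transition state; either would erode or invert the C2/C3 relative configuration. Setting out from 8, its lithium enolate (LiN(SiMe3)2, THF) should be allylated with cinnamyl methyl carbonate under [Ir(cod)Cl]2 and a chiral phosphoramidite ligand (branch-selective allylic alkylation). This sets C3 under catalyst control and gives 4-methoxybenzyl (2S,3S)-2-(3,5-dimethoxyphenoxy)-2-{4-[(4-methoxybenzyl)oxy]phenyl}-3-phenylpent-4-enoate F3 after separation from its C2 epimer. OsO4/NaIO4 cleavage of the vinyl group through the diol F4 comes back to the route at 15.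

Step 9. Carbon migration may compete with the hydride shift, and Lewis-acid-induced enolisation of the α-phenyl aldehyde may epimerise C3 or expel the aryloxy group by β-elimination. Setting out from 15, Pinnick oxidation (NaClO2, NaH2PO4, 2-methylbut-2-ene, tBuOH/H2O) should give the carboxylic acid F5, and 1,1'-carbonyldiimidazole in THF its acyl imidazole F6. C-acylation of the magnesium salt of ethyl hydrogen malonate (MgCl2, Et3N) should give the acylmalonic acid half-ester F7, which loses CO2 on acidic work-up and comes back to the route at 16.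

Further compounds
F1 | step 11 | 2-[(1S,2S)-substituted]malonic acid monoethyl ester from water capture of ketene 18 (C4 epimers) | COc1cc(OC)cc(O[C@](C(=O)OCc2ccc(OC)cc2)(c2ccc(OCc3ccc(OC)cc3)cc2)[C@H](c2ccccc2)C(C(=O)O)C(=O)OCC)c1
F2 | step 11 | mixed trifluoroacetic anhydride of F1 | COc1cc(OC)cc(O[C@](C(=O)OCc2ccc(OC)cc2)(c2ccc(OCc3ccc(OC)cc3)cc2)[C@H](c2ccccc2)C(C(=O)OC(=O)C(F)(F)F)C(=O)OCC)c1
F3 | step 7 | 4-methoxybenzyl (2S,3S)-2-(3,5-dimethoxyphenoxy)-2-{4-[(4-methoxybenzyl)oxy]phenyl}-3-phenylpent-4-enoate | COc1cc(OC)cc(O[C@](C(=O)OCc2ccc(OC)cc2)(c2ccc(OCc3ccc(OC)cc3)cc2)[C@H](c2ccccc2)C=C)c1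
F4 | step 7 | 4,5-diol of F3 (diol epimers) | COc1cc(OC)cc(O[C@](C(=O)OCc2ccc(OC)cc2)(c2ccc(OCc3ccc(OC)cc3)cc2)[C@H](c2ccccc2)C(O)CO)c1
F5 | step 9 | (2S,3S)-3-(3,5-dimethoxyphenoxy)-4-[(4-methoxybenzyl)oxy]-3-{4-[(4-methoxybenzyl)oxy]phenyl}-4-oxo-2-phenylbutanoic acid | COc1cc(OC)cc(O[C@](C(=O)OCc2ccc(OC)cc2)(c2ccc(OCc3ccc(OC)cc3)cc2)[C@H](c2ccccc2)C(=O)O)c1
F6 | step 9 | acyl imidazole of F5 | COc1cc(OC)cc(O[C@](C(=O)OCc2ccc(OC)cc2)(c2ccc(OCc3ccc(OC)cc3)cc2)[C@H](c2ccccc2)C(=O)n2ccnc2)c1
F7 | step 9 | acylmalonic acid monoethyl ester from F6 | COc1cc(OC)cc(O[C@](C(=O)OCc2ccc(OC)cc2)(c2ccc(OCc3ccc(OC)cc3)cc2)[C@H](c2ccccc2)C(=O)C(C(=O)O)C(=O)OCC)c1
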